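Locants: ring O1, C2 (bears ring A), C3 (bears C9H2O–angelate), C4 (bears C7'H2–ring B), C5H2.
Cuts, in retrosynthetic order: first the C9–O ester bond. C9 is then raised to a carboxyl group and joined through oxygen to C7' (a γ-aryl lactone). Last, C2–C3 and C4–C5 are cut together.
Enabling feature: C2–O1–C5 is an ArCH–O–CH2 triad, that is, a carbonyl ylide. The cis-related carbons C9 and C7' on C3 and C4 fit into one butenolide ring (C9 = carbonyl, C7' = benzylic C–O) whose C3=C4 bond is the dipolarophile.
Forward: the butenolide ring is closed first by metathesis and the tetrahydrofuran ring is fused onto it by [3+2] cycloaddition. The lactone ring is then opened at C7'–O by hydrogenolysis, and C9 is reduced and esterified.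
Stereochemistry: a lipase resolution fixes C7'. This centre sends the dipole to the opposite face (C3, C4), the ring alkene makes C3/C4 cis, exo placement of ring A sets C2, and C7' is finally erased.

Key step: step 7

Assumption: the lipase follows the usual empirical size rule for secondary alcohols (aryl = large group, vinyl = medium group), so the (R)-alcohol is acetylated and the (S)-alcohol is left.

Step 1
Reactants: 1 veratraldehyde (3,4-dimethoxybenzaldehyde); 2 (trimethylsilyl)methanol
Product: 3 4-{bis[(trimethylsilyl)methoxy]methyl}-1,2-dimethoxybenzene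
Conditions: 2 (2.2 equiv), p-TsOH·H2O (1 mol %), cyclohexane, reflux, Dean–Stark; then Et3N
Reagents that add atoms: none
Why: Acid-catalysed acetalisation of an aromatic aldehyde with a primary alcohol, pulled to completion by azeotropic removal of water; the C–Si bonds tolerate catalytic sulfonic acid and no stereocentre is formed.

Step 2
Reactants: 3 4-{bis[(trimethylsilyl)methoxy]methyl}-1,2-dimethoxybenzene
Product: 4 4-{chloro[(trimethylsilyl)methoxy]methyl}-1,2-dimethoxybenzene (racemic, used crude)
Conditions: AcCl (1.05 equiv), Zn(OAc)2 (0.1 mol %), CH2Cl2, 0 °C to rt; volatiles removed under high vacuum, residue taken up in dry MeCN and used the same day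
Reagents that add atoms: acetyl chloride, CC(=O)Cl
Why: Zinc-catalysed exchange between an acetal and an acyl chloride (the standard α-chloro ether synthesis), in which one silylmethoxy group is acetylated and expelled with help from the electron-rich ring and chloride caps the cation; the new centre is formed racemic and disappears again in step 7.

Step 3
Reactants: 1 veratraldehyde; 5 vinylmagnesium bromide
Product: 6 rac-1-(3,4-dimethoxyphenyl)prop-2-en-1-ol
Conditions: THF, 0 °C; then sat. aq. NH4Cl
Reagents that add atoms: none
Why: 1,2-Addition of a Grignard reagent to a non-enolisable aldehyde; the carbinol centre (the later C7') is formed racemic and is resolved in the next step.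

Step 4
Reactants: 6 rac-1-(3,4-dimethoxyphenyl)prop-2-en-1-ol
Product: 7 (S)-1-(3,4-dimethoxyphenyl)prop-2-en-1-ol
Conditions: vinyl acetate (3 equiv), Burkholderia cepacia lipase (Amano PS), MTBE, 30 °C, stopped just past half conversion; chromatography on Et3N-deactivated silica
Reagents that add atoms: none
Why: Lipase-catalysed kinetic resolution by irreversible transesterification, in which the enzyme acetylates the (R)-alcohol and the slow-reacting (S)-alcohol should remain in high enantiomeric purity once conversion passes one half; this sets the only stereocentre brought in from outside.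

Step 5
Reactants: 7 (S)-1-(3,4-dimethoxyphenyl)prop-2-en-1-ol; 8 acryloyl chloride
Product: 9 (S)-1-(3,4-dimethoxyphenyl)prop-2-en-1-yl acrylate
Conditions: Et3N (1.5 equiv), CH2Cl2, −10 °C to 0 °C; filtration through Et3N-deactivated silica
Reagents that add atoms: none
Why: O-Acylation of a secondary alcohol with an acid chloride and an amine base; the C–O bond at the stereocentre is not broken, so the configuration is retained, and the cold basic medium suppresses ionisation of the benzylic, allylic ester.

Step 6
Reactants: 9 (S)-1-(3,4-dimethoxyphenyl)prop-2-en-1-yl acrylate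
Product: 10 (S)-5-(3,4-dimethoxyphenyl)furan-2(5H)-one
Conditions: second-generation Grubbs catalyst, RuCl2(=CHPh)(PCy3)(SIMes) (3 mol %), CH2Cl2 (0.01 M), reflux
Reagents that add atoms: none
Why: Ring-closing metathesis of an allyl acrylate to a butenolide, a standard use of this catalyst, which engages the allylic vinyl group first and then the acrylate; loss of ethene drives the reaction and the stereocentre is a spectator.

Step 7
Reactants: 4 4-{chloro[(trimethylsilyl)methoxy]methyl}-1,2-dimethoxybenzene; 10 (S)-5-(3,4-dimethoxyphenyl)furan-2(5H)-one
Product: 12 (1S,4S,5R,8S)-4,8-bis(3,4-dimethoxyphenyl)-3,7-dioxabicyclo[3.3.0]octan-2-one (cis-fused, both aryl groups exo), via carbonyl ylide 11 (not isolated)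
Conditions: 4 (3 equiv, MeCN solution added over 2 h), CsF (flame-dried, 6 equiv), MeCN, 0 °C to rt, Ar
Reagents that add atoms: none
Why: The C–Cl bond of 4, loosened by the para-methoxy group, ionises in MeCN while fluoride removes the silyl group (1,3-elimination), which gives ylide 11, a 4π dipole with its negative charge mainly on the CH2 terminus (C5) and its positive charge on the benzylic terminus (C2). The closest known reaction type is the CsF-induced formation of non-stabilised carbonyl ylides from α-chloroalkyl silylmethyl ethers and their [3+2] cycloaddition to acrylates, maleates, fumarates and enones, applied here to a cyclic enoate. The tetrahydrofuran ring closes in a single suprafacial [π4s+π2s] event in which C4–C5 and C2–C3 form together, so it is an intermolecular annulation onto the lactone and can only be cis-fused. C3 and C4 are controlled by the Z-alkene locked in the five-membered ring and by the C7' aryl group next to C4, which blocks one face so that both bonds form anti to it; C2 is controlled by the exo orientation of ring A, which keeps it on the convex face and trans to C9. The step needs regioselectivity (C5 to the β-carbon C4, C2 to the α-carbon C3), which the match between the nucleophilic CH2 end of 11 and the electrophilic β-carbon of the enoate secures, and it needs 10 to keep its configuration at the acidic γ-position, for which the barely soluble fluoride, the low temperature and the excess of 4 are chosen.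

Step 8
Reactants: 12 (1S,4S,5R,8S)-4,8-bis(3,4-dimethoxyphenyl)-3,7-dioxabicyclo[3.3.0]octan-2-one
Product: 13 (2S,3S,4R)-4-(3,4-dimethoxybenzyl)-2-(3,4-dimethoxyphenyl)tetrahydrofuran-3-carboxylic acid
Conditions: H2 (1 atm), 10% Pd/C, pyridine (0.5 equiv), EtOAc–MeOH, rt, stopped after uptake of one equivalent of H2; dilute citric acid work-up
Reagents that add atoms: none
Why: Catalytic hydrogenolysis of a benzylic ester C–O bond, where carboxylate is a far better leaving group than the ring alkoxide and amine-moderated Pd/C spares benzylic ethers while still cleaving benzylic esters, so C7'–O should break and C2–O1 persist; C7' becomes CH2 and C2, C3 and C4 are not touched.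

Step 9
Reactants: 13 (2S,3S,4R)-4-(3,4-dimethoxybenzyl)-2-(3,4-dimethoxyphenyl)tetrahydrofuran-3-carboxylic acid
Product: 14 [(2S,3R,4R)-4-(3,4-dimethoxybenzyl)-2-(3,4-dimethoxyphenyl)tetrahydrofuran-3-yl]methanol
Conditions: LiAlH4 (2 equiv), THF, 0 °C to rt; Fieser work-up (H2O, aq. NaOH, H2O)
Reagents that add atoms: none
Why: Hydride reduction of a carboxylic acid to the primary alcohol; the acid is deprotonated first, which protects C3 from enolisation, and aryl and alkyl ethers are inert to LiAlH4 (the descriptor at C3 changes only because the priorities change).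

Step 10
Reactants: 14 [(2S,3R,4R)-4-(3,4-dimethoxybenzyl)-2-(3,4-dimethoxyphenyl)tetrahydrofuran-3-yl]methanol; 15 angelic acid ((Z)-2-methylbut-2-enoic acid)
Product: 16 leoligin, [(2S,3R,4R)-4-(3,4-dimethoxybenzyl)-2-(3,4-dimethoxyphenyl)tetrahydrofuran-3-yl]methyl (Z)-2-methylbut-2-enoate
Conditions: PPh3 (1.5 equiv), DIAD (1.5 equiv), THF, 0 °C to rt
Reagents that add atoms: none
Why: Mitsunobu esterification, in which the primary hydroxyl at C9 is activated and displaced by angelate, so the acid is never turned into an acylating agent and its Z-alkene has no pathway to the E isomer; no ring stereocentre takes part.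

Compound list
1 | veratraldehyde (3,4-dimethoxybenzaldehyde) | COc1ccc(C=O)cc1OC | starting material
2 | (trimethylsilyl)methanol | C[Si](C)(C)CO | starting material
3 | 4-{bis[(trimethylsilyl)methoxy]methyl}-1,2-dimethoxybenzene | COc1ccc(C(OC[Si](C)(C)C)OC[Si](C)(C)C)cc1OC | intermediate
4 | 4-{chloro[(trimethylsilyl)methoxy]methyl}-1,2-dimethoxybenzene (racemic) | COc1ccc(C(Cl)OC[Si](C)(C)C)cc1OC | intermediate
5 | vinylmagnesium bromide | C=C[Mg]Br | starting material
6 | rac-1-(3,4-dimethoxyphenyl)prop-2-en-1-ol | C=CC(O)c1ccc(OC)c(OC)c1 | intermediate
7 | (S)-1-(3,4-dimethoxyphenyl)prop-2-en-1-ol | C=C[C@H](O)c1ccc(OC)c(OC)c1 | intermediate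
8 | acryloyl chloride | C=CC(=O)Cl | starting material
9 | (S)-1-(3,4-dimethoxyphenyl)prop-2-en-1-yl acrylate | C=C[C@H](OC(=O)C=C)c1ccc(OC)c(OC)c1 | intermediate
10 | (S)-5-(3,4-dimethoxyphenyl)furan-2(5H)-one | O=C1C=C[C@H](O1)c1ccc(OC)c(OC)c1 | intermediate
11 | (3,4-dimethoxybenzylidene)oxonio methanide (carbonyl ylide, not isolated) | COc1ccc(C=[O+][CH2-])cc1OC | intermediate
12 | (1S,4S,5R,8S)-4,8-bis(3,4-dimethoxyphenyl)-3,7-dioxabicyclo[3.3.0]octan-2-one | O=C2[C@H]1[C@@H]([C@H](O2)c3ccc(OC)c(OC)c3)CO[C@@H]1c1ccc(OC)c(OC)c1 | intermediate
13 | (2S,3S,4R)-4-(3,4-dimethoxybenzyl)-2-(3,4-dimethoxyphenyl)tetrahydrofuran-3-carboxylic acid | OC(=O)[C@H]1[C@@H](Cc2ccc(OC)c(OC)c2)CO[C@@H]1c1ccc(OC)c(OC)c1 | intermediate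
14 | [(2S,3R,4R)-4-(3,4-dimethoxybenzyl)-2-(3,4-dimethoxyphenyl)tetrahydrofuran-3-yl]methanol | OC[C@H]1[C@@H](Cc2ccc(OC)c(OC)c2)CO[C@@H]1c1ccc(OC)c(OC)c1 | intermediate
15 | angelic acid ((Z)-2-methylbut-2-enoic acid) | C/C=C(/C)C(=O)O | starting material
16 | leoligin | C/C=C(/C)C(=O)OC[C@H]1[C@@H](Cc2ccc(OC)c(OC)c2)CO[C@@H]1c1ccc(OC)c(OC)c1 | target

Total step count: 10. Longest linear sequence: 8 steps (steps 3 to 10, from veratraldehyde). Steps 1 and 2 form the short second branch, and step 2 is run just before step 7.

Steps most likely to fail

1. Step 7.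
- The ylide may be lost faster than the 1,2-disubstituted ring alkene captures it, through closure to the oxirane, capture by traces of aldehyde, or self-reaction.
- Regio- or exo/endo selectivity may be poor. Loss of exo selectivity alone could be repaired by acid equilibration at the benzylic ether carbon C2.
- Fluoride may enolise the butenolide at its γ-position and erode its configuration.
- Fallback: the tetrahydrofuran is built by a radical cyclisation that sets out from 7, whose carbinol carbon already has the configuration required at C2, and rejoins the route at 14. O-Alkylation of 7 with propargyl bromide (NaH, THF) gives 1,2-dimethoxy-4-[(1S)-1-(prop-2-yn-1-yloxy)prop-2-en-1-yl]benzene F1. Treatment with mCPBA (NaHCO3, CH2Cl2) epoxidises the vinyl group to 2-[(R)-(3,4-dimethoxyphenyl)(prop-2-yn-1-yloxy)methyl]oxirane F2, of which both epimers at the oxirane carbon serve. Cp2TiCl (trivalent titanium, made from Cp2TiCl2 and Zn dust in THF) opens the oxirane to the C3 radical. This radical closes 5-exo-dig onto the alkyne, trans to ring A, and should give [(2S,3R)-2-(3,4-dimethoxyphenyl)-4-methylidenetetrahydrofuran-3-yl]methanol F3. Hydroboration with excess 9-BBN delivers hydrogen to C4 on the face opposite C9 and gives the B-alkyl-9-borabicyclo[3.3.1]nonane F4, whose hydroxyl is carried as its borinate. This is coupled in the same flask with 4-bromo-1,2-dimethoxybenzene (B-alkyl Suzuki–Miyaura coupling, PdCl2(dppf), aq. NaOH, THF, reflux) to give 14.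

2. Step 8.
- The C2–O1 benzylic ether may be hydrogenolysed alongside or after the lactone C7'–O bond.
- Conversely, the amine-moderated catalyst may fail to cleave the hindered secondary benzylic ester.
- Fallback: catalytic hydrogenolysis is replaced by nucleophilic O-alkyl cleavage followed by radical reduction, setting out from 12 and returning at 13. Sodium phenylselenide (PhSeSePh, NaH, THF; then DMF, 100 °C) attacks the benzylic carbon C7' and releases the carboxylate. Acidification gives (2S,3S,4R)-2-(3,4-dimethoxyphenyl)-4-[(R)-(3,4-dimethoxyphenyl)(phenylselanyl)methyl]tetrahydrofuran-3-carboxylic acid F5. It is drawn with inversion at C7', a centre of no consequence. Bu3SnH and AIBN (toluene, 80 °C) then replace selenium by hydrogen to give 13. Neither operation can touch an ether C–O bond.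

3. Step 2.
- The very electron-rich benzylic chloride may ionise prematurely during its formation or concentration.
- This would lead to hydrolysis, Friedel–Crafts self-alkylation, or chloride-induced loss of the silyl group before a dipolarophile is present.
- Fallback: no covalent halide is made, and the sequence sets out from the storable acetal 3 and rejoins at ylide 11 (hence at 12). In the cycloaddition flask that already holds 10, Me3SiOTf (1 equiv, CH2Cl2–MeCN, −40 °C) removes one silylmethoxy group and gives (3,4-dimethoxybenzylidene)[(trimethylsilyl)methyl]oxonium triflate F6. Subsequent addition of CsF desilylates it to 11. This parallels the formation of azomethine ylides from silylmethyl iminium triflates and CsF.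

Further compounds
F1 | step 7 | 1,2-dimethoxy-4-[(1S)-1-(prop-2-yn-1-yloxy)prop-2-en-1-yl]benzene | C=C[C@H](OCC#C)c1ccc(OC)c(OC)c1
F2 | step 7 | 2-[(R)-(3,4-dimethoxyphenyl)(prop-2-yn-1-yloxy)methyl]oxirane (both epimers at the oxirane carbon) | C1OC1[C@H](OCC#C)c1ccc(OC)c(OC)c1
F3 | step 7 | [(2S,3R)-2-(3,4-dimethoxyphenyl)-4-methylidenetetrahydrofuran-3-yl]methanol | OC[C@H]1C(=C)CO[C@@H]1c1ccc(OC)c(OC)c1
F4 | step 7 | B-alkyl-9-borabicyclo[3.3.1]nonane from F3 (boron on C7', hydroxyl as 9-BBN borinate) | C1CC2CCCC(C1)B2OC[C@H]1[C@@H](CB2C3CCCC2CCC3)CO[C@@H]1c1ccc(OC)c(OC)c1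
F5 | step 8 | (2S,3S,4R)-2-(3,4-dimethoxyphenyl)-4-[(R)-(3,4-dimethoxyphenyl)(phenylselanyl)methyl]tetrahydrofuran-3-carboxylic acid | OC(=O)[C@H]1[C@@H]([C@@H]([Se]c2ccccc2)c2ccc(OC)c(OC)c2)CO[C@@H]1c1ccc(OC)c(OC)c1
F6 | step 2 | (3,4-dimethoxybenzylidene)[(trimethylsilyl)methyl]oxonium triflate | COc1ccc(C=[O+]C[Si](C)(C)C)cc1OC.[O-]S(=O)(=O)C(F)(F)F
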